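## Retrosynthetic overview

- Kazinol E ⇐ MOM removal ⇐ aromatic Claisen rearrangement (C7–O-prenyl → C6 1,1-dimethylallyl) ⇐ prenylation of a C2' bromide on the finished flavan.
- The bromoflavan ⇐ closure of ring C at the C3–C4 bond of an achiral aryl 1-arylvinyl ether that has no link between C3 and C4, with hydride delivery to C2 in the same flask setting the (2S) centre.
- Enabling feature: C4 is the benzylic carbon on ring A that lies ortho to O1 (on C8a) and para to the C7 oxygen, so its cation is doubly stabilised; C3 is the nucleophilic β-carbon of the O1–C2=C3 enol ether, and C2, flanked by O1 and ring B, holds the charge until hydride arrives.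
- The vinyl ether ⇐ methylenation of an aryl ester ⇐ ring A phenol (from 2,4-dihydroxybenzaldehyde) + ring B acid (from 4,5-dibromocatechol by ortho-lithiation/prenylation and Br/Mg exchange/CO2).
- Ring order: rings A and B are bought as arenes; ring C is the only ring formed. C2' stays a bromide through the cationic step because an ortho-prenyl alkene would capture the C2 cation.

Key step: step 8

Assumption (remark on the chemistry): the (R)-configured acid is taken to direct hydride to the Re face of C2, by analogy with 2-arylquinoline reductions; should the (2R)-flavan predominate, the (S)-acid is used without other change. 4,5-Dibromobenzene-1,2-diol is taken as purchased.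

## Route

Step 1
Reactants: 1 2,4-dihydroxybenzaldehyde
Product: 2 2-hydroxy-4-[(3-methylbut-2-en-1-yl)oxy]benzaldehyde
Conditions: prenyl bromide (1.05 equiv), K2CO3 (1.0 equiv), acetone, 50 °C
Reagents that add atoms: prenyl bromide (1-bromo-3-methylbut-2-ene), CC(C)=CCBr
Why: Williamson ether synthesis, in which the 2-OH is held in a hydrogen bond to the formyl group and is less acidic, so alkylation should occur at O4 only.

Step 2
Reactants: 2 2-hydroxy-4-[(3-methylbut-2-en-1-yl)oxy]benzaldehyde
Product: 4 2-(methoxymethyl)-5-[(3-methylbut-2-en-1-yl)oxy]phenol, via salicyl alcohol 3 (not isolated)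
Conditions: NaBH4 (0.5 equiv), MeOH, 0 °C; then AcOH (quench), PPTS (10 mol%), MeOH, 40 °C
Reagents that add atoms: methanol, CO
Why: Borohydride reduction followed by acid-catalysed SN1 etherification, in which the benzylic cation of 3 (stabilised by the ortho-hydroxyl and para-alkoxy groups) is captured by the solvent, turning a self-condensing alcohol into a stable leaving group for step 8 while the phenol stays free.

Step 3
Reactants: 5 4,5-dibromobenzene-1,2-diol
Product: 6 1,2-dibromo-4,5-bis(methoxymethoxy)benzene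
Conditions: MOMCl (2.5 equiv), i-Pr2NEt (3 equiv), CH2Cl2, 0 °C → rt
Reagents that add atoms: chloromethyl methyl ether (MOMCl), COCCl
Why: O-alkylation of both phenols with the α-chloro ether (acetal protection) gives groups that direct the next lithiation and can be removed later without hydrogenation.

Step 4
Reactants: 6 1,2-dibromo-4,5-bis(methoxymethoxy)benzene
Product: 8 1,2-dibromo-4,5-bis(methoxymethoxy)-3-(3-methylbut-2-en-1-yl)benzene, via aryllithium 7 (not isolated)
Conditions: LDA (1.1 equiv), THF, −78 °C (6 added to the base); then CuBr·SMe2 (10 mol%), prenyl bromide (1.3 equiv), −78 → −40 °C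
Reagents that add atoms: prenyl bromide (1-bromo-3-methylbut-2-ene), CC(C)=CCBr
Why: Directed ortho-lithiation at the C–H flanked by Br and OMOM (the two such positions are equivalent by symmetry) and Cu-catalysed SN2 allylation at the primary carbon of prenyl bromide, with the low temperature holding back aryne formation and halogen migration of the ortho-bromoaryllithium.

Step 5
Reactants: 8 1,2-dibromo-4,5-bis(methoxymethoxy)-3-(3-methylbut-2-en-1-yl)benzene
Product: 10 2-bromo-4,5-bis(methoxymethoxy)-3-(3-methylbut-2-en-1-yl)benzoic acid, via arylmagnesium chloride 9 (not isolated)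
Conditions: i-PrMgCl·LiCl (1.1 equiv), THF, −20 °C; then CO2 (gas), −20 °C → rt; 1 M HCl to pH 3, 0 °C
Reagents that add atoms: carbon dioxide, O=C=O
Why: Bromine–magnesium exchange with the turbo-Grignard reagent should occur at the bromine flanked by H and not at the one buttressed by the prenyl group (steric and inductive control), the ortho-bromoarylmagnesium does not eliminate at this temperature, and carboxylation gives the acid.

Step 6
Reactants: 4 2-(methoxymethyl)-5-[(3-methylbut-2-en-1-yl)oxy]phenol; 10 2-bromo-4,5-bis(methoxymethoxy)-3-(3-methylbut-2-en-1-yl)benzoic acid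
Product: 11 2-(methoxymethyl)-5-[(3-methylbut-2-en-1-yl)oxy]phenyl 2-bromo-4,5-bis(methoxymethoxy)-3-(3-methylbut-2-en-1-yl)benzoate
Conditions: DCC (1.2 equiv), DMAP (10 mol%), CH2Cl2, 0 °C → rt
Reagents that add atoms: none
Why: Steglich esterification of a phenol with a mono-ortho-substituted benzoic acid, with no competing nucleophile in either partner.

Step 7
Reactants: 11 2-(methoxymethyl)-5-[(3-methylbut-2-en-1-yl)oxy]phenyl 2-bromo-4,5-bis(methoxymethoxy)-3-(3-methylbut-2-en-1-yl)benzoate
Product: 12 2-bromo-4,5-bis(methoxymethoxy)-1-(1-{2-(methoxymethyl)-5-[(3-methylbut-2-en-1-yl)oxy]phenoxy}ethenyl)-3-(3-methylbut-2-en-1-yl)benzene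
Conditions: Cp2TiMe2 (dimethyltitanocene, 3 equiv), toluene, 70 °C, dark; filtration through basic alumina
Reagents that add atoms: dimethyltitanocene (Cp2TiMe2), C[Ti+2]C.c1cc[cH-]c1.c1cc[cH-]c1
Why: Petasis methylenation, in which thermally generated Cp2Ti=CH2 converts the aryl ester carbonyl into the 1,1-disubstituted enol ether under non-acidic conditions that spare the MOM groups, the benzylic ether and the aryl bromide.

Step 8
Reactants: 12 2-bromo-4,5-bis(methoxymethoxy)-1-(1-{2-(methoxymethyl)-5-[(3-methylbut-2-en-1-yl)oxy]phenoxy}ethenyl)-3-(3-methylbut-2-en-1-yl)benzene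
Product: 14 (2S)-2-[2-bromo-4,5-bis(methoxymethoxy)-3-(3-methylbut-2-en-1-yl)phenyl]-7-[(3-methylbut-2-en-1-yl)oxy]chromane, via 4H-chromene 13 (not isolated)
Conditions: (R)-3,3'-bis(2,4,6-triisopropylphenyl)-BINOL N-triflylphosphoramide (5 mol%), 5 Å MS, toluene (0.01 M), 0 °C → rt; then Hantzsch ester (diethyl 2,6-dimethyl-1,4-dihydropyridine-3,5-dicarboxylate, 1.3 equiv), 0 °C → rt
Reagents that add atoms: none
Why: Proposed new method: the strong chiral Brønsted acid ionises the benzylic methyl ether of 12 to a C4 benzyl cation stabilised by O1 (ortho) and the C7 oxygen (para), and the β-carbon (C3) of the aryl enol ether attacks it in a 6-endo-trig closure of ring C, giving a C2 oxocarbenium ion that loses a proton to the 4H-chromene 13. In the second stage the acid reprotonates C3 of 13 and the Hantzsch ester, hydrogen-bonded to the chiral phosphoramide anion of the ion pair, transfers hydride to the Re face of C2, so the counter-anion is the controlling element for the (2S) centre. The closest known reaction types are the acid-catalysed SN1 alkylation of enol ethers by stabilised benzylic cations, the chiral phosphoric acid/Hantzsch ester cascade reduction of 2-arylquinolines through a cyclic 2-aryl iminium ion, and chiral-anion control over additions to cyclic oxocarbenium ions; coupling a benzylic ionisation/cyclisation in one flask to an ion-pair reduction of a 2-aryl oxocarbenium ion has no direct precedent. The step needs chemoselectivity for the intramolecular enol ether over the arenes and trisubstituted alkenes, which the higher nucleophilicity of the enol ether and the six-membered transition state should secure, and it needs the C2 cation to survive until hydride arrives, which is why C2' carries bromine and not prenyl (an ortho-prenyl alkene would trap the C2 cation as an indane). Adding the Hantzsch ester only after ring closure keeps the free acid available for the ionisation and prevents reduction of the protonated, uncyclised enol ether, and the molecular sieves take up the methanol that is set free.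

Step 9
Reactants: 14 (2S)-2-[2-bromo-4,5-bis(methoxymethoxy)-3-(3-methylbut-2-en-1-yl)phenyl]-7-[(3-methylbut-2-en-1-yl)oxy]chromane
Product: 16 (2S)-2-[4,5-bis(methoxymethoxy)-2,3-bis(3-methylbut-2-en-1-yl)phenyl]-7-[(3-methylbut-2-en-1-yl)oxy]chromane, via aryllithium 15 (not isolated)
Conditions: t-BuLi (2.05 equiv), THF, −78 °C; then CuBr·SMe2 (10 mol%), prenyl bromide (1.5 equiv), −78 → 0 °C
Reagents that add atoms: prenyl bromide (1-bromo-3-methylbut-2-ene), CC(C)=CCBr
Why: Bromine–lithium exchange is faster than any deprotonation at −78 °C and Cu-catalysed SN2 allylation of the aryllithium installs the linear C2' prenyl group, while the C2–H is not acidic enough to be touched, so the stereocentre is kept.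

Step 10
Reactants: 16 (2S)-2-[4,5-bis(methoxymethoxy)-2,3-bis(3-methylbut-2-en-1-yl)phenyl]-7-[(3-methylbut-2-en-1-yl)oxy]chromane
Product: 17 (2S)-2-[4,5-bis(methoxymethoxy)-2,3-bis(3-methylbut-2-en-1-yl)phenyl]-6-(2-methylbut-3-en-2-yl)chroman-7-ol
Conditions: EtOH/H2O (4:1), 140 °C, sealed tube
Reagents that add atoms: none
Why: Aromatic Claisen rearrangement, in which the [3,3] shift of the C7 prenyl ether (which served as the C7–O protecting group until now) should deliver the tertiary allyl carbon to C6, the ortho position not flanked by O1 (C8 is the hindered alternative and the para position C4a is substituted), and tautomerisation gives the 7-hydroxy-6-(1,1-dimethylallyl) pattern without touching C2.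

Step 11
Reactants: 17 (2S)-2-[4,5-bis(methoxymethoxy)-2,3-bis(3-methylbut-2-en-1-yl)phenyl]-6-(2-methylbut-3-en-2-yl)chroman-7-ol
Product: 18 Kazinol E (5-[(2S)-7-hydroxy-6-(2-methylbut-3-en-2-yl)chroman-2-yl]-3,4-bis(3-methylbut-2-en-1-yl)benzene-1,2-diol)
Conditions: HCl (0.5 M in MeOH), 25 °C, argon
Reagents that add atoms: none
Why: Acid-catalysed acetal exchange transfers both methoxymethyl groups to methanol, and dilute acid at room temperature is chosen so that the ortho-prenyl and ortho-dimethylallyl phenols should not cyclise and the benzylic C2–O1 bond should not ionise.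

## Compound list

1 | 2,4-dihydroxybenzaldehyde | O=Cc1ccc(O)cc1O | starting material
2 | 2-hydroxy-4-[(3-methylbut-2-en-1-yl)oxy]benzaldehyde | CC(C)=CCOc1ccc(C=O)c(O)c1 | intermediate
3 | 2-(hydroxymethyl)-5-[(3-methylbut-2-en-1-yl)oxy]phenol (not isolated) | CC(C)=CCOc1ccc(CO)c(O)c1 | intermediate
4 | 2-(methoxymethyl)-5-[(3-methylbut-2-en-1-yl)oxy]phenol | CC(C)=CCOc1ccc(COC)c(O)c1 | intermediate
5 | 4,5-dibromobenzene-1,2-diol | Oc1cc(Br)c(Br)cc1O | starting material
6 | 1,2-dibromo-4,5-bis(methoxymethoxy)benzene | COCOc1cc(Br)c(Br)cc1OCOC | intermediate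
7 | [2,3-dibromo-5,6-bis(methoxymethoxy)phenyl]lithium (not isolated) | COCOc1cc(Br)c(Br)c([Li])c1OCOC | intermediate
8 | 1,2-dibromo-4,5-bis(methoxymethoxy)-3-(3-methylbut-2-en-1-yl)benzene | COCOc1cc(Br)c(Br)c(CC=C(C)C)c1OCOC | intermediate
9 | [2-bromo-4,5-bis(methoxymethoxy)-3-(3-methylbut-2-en-1-yl)phenyl]magnesium chloride (not isolated) | COCOc1cc([Mg]Cl)c(Br)c(CC=C(C)C)c1OCOC | intermediate
10 | 2-bromo-4,5-bis(methoxymethoxy)-3-(3-methylbut-2-en-1-yl)benzoic acid | COCOc1cc(C(=O)O)c(Br)c(CC=C(C)C)c1OCOC | intermediate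
11 | 2-(methoxymethyl)-5-[(3-methylbut-2-en-1-yl)oxy]phenyl 2-bromo-4,5-bis(methoxymethoxy)-3-(3-methylbut-2-en-1-yl)benzoate | COCc1ccc(OCC=C(C)C)cc1OC(=O)c1cc(OCOC)c(OCOC)c(CC=C(C)C)c1Br | intermediate
12 | 2-bromo-4,5-bis(methoxymethoxy)-1-(1-{2-(methoxymethyl)-5-[(3-methylbut-2-en-1-yl)oxy]phenoxy}ethenyl)-3-(3-methylbut-2-en-1-yl)benzene (aryl 1-arylvinyl ether) | COCc1ccc(OCC=C(C)C)cc1OC(=C)c1cc(OCOC)c(OCOC)c(CC=C(C)C)c1Br | intermediate
13 | 2-[2-bromo-4,5-bis(methoxymethoxy)-3-(3-methylbut-2-en-1-yl)phenyl]-7-[(3-methylbut-2-en-1-yl)oxy]-4H-chromene (not isolated) | CC(C)=CCOc1ccc2c(c1)OC(c1cc(OCOC)c(OCOC)c(CC=C(C)C)c1Br)=CC2 | intermediate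
14 | (2S)-2-[2-bromo-4,5-bis(methoxymethoxy)-3-(3-methylbut-2-en-1-yl)phenyl]-7-[(3-methylbut-2-en-1-yl)oxy]chromane | CC(C)=CCOc1ccc2c(c1)O[C@H](c1cc(OCOC)c(OCOC)c(CC=C(C)C)c1Br)CC2 | intermediate
15 | {3,4-bis(methoxymethoxy)-2-(3-methylbut-2-en-1-yl)-6-[(2S)-7-[(3-methylbut-2-en-1-yl)oxy]chroman-2-yl]phenyl}lithium (not isolated) | CC(C)=CCOc1ccc2c(c1)O[C@H](c1cc(OCOC)c(OCOC)c(CC=C(C)C)c1[Li])CC2 | intermediate
16 | (2S)-2-[4,5-bis(methoxymethoxy)-2,3-bis(3-methylbut-2-en-1-yl)phenyl]-7-[(3-methylbut-2-en-1-yl)oxy]chromane | CC(C)=CCOc1ccc2c(c1)O[C@H](c1cc(OCOC)c(OCOC)c(CC=C(C)C)c1CC=C(C)C)CC2 | intermediate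
17 | (2S)-2-[4,5-bis(methoxymethoxy)-2,3-bis(3-methylbut-2-en-1-yl)phenyl]-6-(2-methylbut-3-en-2-yl)chroman-7-ol | C=CC(C)(C)c1cc2c(cc1O)O[C@H](c1cc(OCOC)c(OCOC)c(CC=C(C)C)c1CC=C(C)C)CC2 | intermediate
18 | Kazinol E, 5-[(2S)-7-hydroxy-6-(2-methylbut-3-en-2-yl)chroman-2-yl]-3,4-bis(3-methylbut-2-en-1-yl)benzene-1,2-diol | C=CC(C)(C)c1cc2c(cc1O)O[C@H](c1cc(O)c(O)c(CC=C(C)C)c1CC=C(C)C)CC2 | target

## Step count and risks

Total step count: 11. Longest linear sequence: 9 steps (5 → 6 → 8 → 10 → 11 → 12 → 14 → 16 → 17 → 18, steps 3 to 11).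

Steps most likely to fail:

Step 8 (carries the label). The hydride transfer to the C2 oxocarbenium ion pair may show poor facial selectivity, because the cation offers no hydrogen-bond handle to the chiral anion; the enol ether may also be lost to methanolysis before the benzylic ether ionises. The fallback uses known chemistry, sets out from 12 and comes back at 14. Compound 12 is cyclised with an achiral acid (diphenyl phosphate, 10 mol%, toluene, 5 Å MS) to 13, and wet THF/PPTS at 40 °C then opens the cyclic enol ether to the ketone 1-[2-bromo-4,5-bis(methoxymethoxy)-3-(3-methylbut-2-en-1-yl)phenyl]-3-{2-hydroxy-4-[(3-methylbut-2-en-1-yl)oxy]phenyl}propan-1-one F1. CBS reduction ((S)-2-methyl-CBS-oxazaborolidine, BH3·SMe2, THF, −20 °C; aryl as the large group) should give the (1R)-carbinol (1R)-1-[2-bromo-4,5-bis(methoxymethoxy)-3-(3-methylbut-2-en-1-yl)phenyl]-3-{2-hydroxy-4-[(3-methylbut-2-en-1-yl)oxy]phenyl}propan-1-ol F2. Mitsunobu cyclisation (PPh3, DIAD, THF, 0 °C) closes the pyran ring through O1–C2 with inversion to give 14.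

Step 10. The sigmatropic shift may go to C8 instead of C6, or the prenyl ether may ionise at the temperature needed, giving [1,3]-shifted or cyclised products. The fallback builds the group at C6 by aromatic substitution instead of rearrangement; it sets out from 16 and comes back at 17. Pd(PPh3)4 (5 mol%) with morpholine in THF removes the O-prenyl group to give the phenol (2S)-2-[4,5-bis(methoxymethoxy)-2,3-bis(3-methylbut-2-en-1-yl)phenyl]chroman-7-ol F3. The preformed Nicholas salt [Co2(CO)6(HC≡C–CMe2)]BF4 (CH2Cl2, −40 °C, 2,6-di-tert-butylpyridine) should alkylate the most nucleophilic and least hindered ring carbon, C6 (ortho to the C7 hydroxyl, para to O1), giving the hexacarbonyldicobalt complex of (2S)-2-[4,5-bis(methoxymethoxy)-2,3-bis(3-methylbut-2-en-1-yl)phenyl]-6-(2-methylbut-3-yn-2-yl)chroman-7-ol F4. Decomplexation with Me3NO in THF frees the alkyne (2S)-2-[4,5-bis(methoxymethoxy)-2,3-bis(3-methylbut-2-en-1-yl)phenyl]-6-(2-methylbut-3-yn-2-yl)chroman-7-ol F5, and semi-hydrogenation (H2, Pd/CaCO3/Pb(OAc)2, quinoline, EtOAc) gives 17.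

Step 9. The hindered aryllithium may be protonated before it is alkylated (loss of bromine without C–C bond formation), or the base may attack the allylic ether. The fallback changes the order of the last operations and makes the bond by cross-coupling; it sets out from 14 and comes back at 17. The Claisen rearrangement of step 10 is run first on 14 (EtOH/H2O 4:1, 140 °C) to give the bromophenol (2S)-2-[2-bromo-4,5-bis(methoxymethoxy)-3-(3-methylbut-2-en-1-yl)phenyl]-6-(2-methylbut-3-en-2-yl)chroman-7-ol F6. An α-selective Suzuki–Miyaura coupling with prenylboronic acid pinacol ester ([(IPent)PdCl2(3-chloropyridine)], 2 mol%, KOH, THF, 70 °C) then gives 17.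

Further compounds
F1 | step 8 | 1-[2-bromo-4,5-bis(methoxymethoxy)-3-(3-methylbut-2-en-1-yl)phenyl]-3-{2-hydroxy-4-[(3-methylbut-2-en-1-yl)oxy]phenyl}propan-1-one | O=C(CCc1ccc(OCC=C(C)C)cc1O)c1cc(OCOC)c(OCOC)c(CC=C(C)C)c1Br
F2 | step 8 | (1R)-1-[2-bromo-4,5-bis(methoxymethoxy)-3-(3-methylbut-2-en-1-yl)phenyl]-3-{2-hydroxy-4-[(3-methylbut-2-en-1-yl)oxy]phenyl}propan-1-ol | O[C@H](CCc1ccc(OCC=C(C)C)cc1O)c1cc(OCOC)c(OCOC)c(CC=C(C)C)c1Br
F3 | step 10 | (2S)-2-[4,5-bis(methoxymethoxy)-2,3-bis(3-methylbut-2-en-1-yl)phenyl]chroman-7-ol | Oc1ccc2c(c1)O[C@H](c1cc(OCOC)c(OCOC)c(CC=C(C)C)c1CC=C(C)C)CC2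
F4 | step 10 | hexacarbonyldicobalt complex of (2S)-2-[4,5-bis(methoxymethoxy)-2,3-bis(3-methylbut-2-en-1-yl)phenyl]-6-(2-methylbut-3-yn-2-yl)chroman-7-ol | CC(C)(c1cc2c(cc1O)O[C@H](c1cc(OCOC)c(OCOC)c(CC=C(C)C)c1CC=C(C)C)CC2)C12[CH]3[Co]1(=C=O)(=C=O)(=C=O)[Co]23(=C=O)(=C=O)=C=O
F5 | step 10 | (2S)-2-[4,5-bis(methoxymethoxy)-2,3-bis(3-methylbut-2-en-1-yl)phenyl]-6-(2-methylbut-3-yn-2-yl)chroman-7-ol | C#CC(C)(C)c1cc2c(cc1O)O[C@H](c1cc(OCOC)c(OCOC)c(CC=C(C)C)c1CC=C(C)C)CC2
F6 | step 9 | (2S)-2-[2-bromo-4,5-bis(methoxymethoxy)-3-(3-methylbut-2-en-1-yl)phenyl]-6-(2-methylbut-3-en-2-yl)chroman-7-ol | C=CC(C)(C)c1cc2c(cc1O)O[C@H](c1cc(OCOC)c(OCOC)c(CC=C(C)C)c1Br)CC2
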